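**Retrosynthetic overview**
1. Target 33 ← reagent-controlled double epoxidation (Shi) of the macrocyclic (3Z,7E)-diene acetate 31; both oxiranes are made last.
2. 31 ← closure of the twelve-membered ring at C2–C3 by a nickel-catalysed intramolecular alkyl bromide/alkenyl iodide reductive coupling of seco-acetate 30.
3. 30 ← C10–C11 bond by chromium-mediated 2-acylallylation joining ring A dibromide 13 and C10 aldehyde 27; this sets C10 and C11 and creates the methylidene ketone.
4. 13 (ring A, made first) ← Robinson annulation, dehydrogenation, rhodium-catalysed desymmetrising vinylation, Baylis–Hillman reaction, ozonolysis, Appel reaction.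
5. 27 ← but-3-yn-1-ol by zirconium-catalysed carboalumination/ethylene oxide opening (E-alkene), then carbocupration of propyne/iodination (Z-alkenyl iodide).

Assumption: the stereodescriptors are taken exactly as drawn. Bicyclic compounds are numbered verticillane-style: C1 = bridgehead CH bearing C2H2 and C14H2, C10 = acetoxy carbon, C11 = second bridgehead, C12 = methylidene carbon, C13 = C=O, C15 = CMe2. In this numbering the target is 1R,3R,4S,7R,8R,10R,11S. The 3,4-oxirane is cis (from a Z-alkene), the 7,8-oxirane is trans (from an E-alkene), and the C2 and C10 substituents on ring A are trans. Ligand and catalyst enantiomers are chosen by analogy with parent cases and have not been tested on these substrates.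

**Ring A branch**

Step 1
Reactants: 1 isobutyraldehyde (2-methylpropanal); 2 methyl vinyl ketone (but-3-en-2-one)
Product: 5 4,4-dimethylcyclohex-2-en-1-one, via keto-aldehyde 3 (not isolated), via aldol 4 (not isolated)
Conditions: H2SO4 (cat.), toluene, 45 °C then reflux (Dean–Stark)
Reagents that add atoms: none
Why: Acid-catalysed Robinson annulation (Michael addition of the aldehyde enol to the enone, then intramolecular aldol condensation) gives the gem-dimethyl enone; no stereocentre is formed.

Step 2
Reactants: 5 4,4-dimethylcyclohex-2-en-1-one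
Product: 6 4,4-dimethylcyclohexa-2,5-dien-1-one
Conditions: DDQ (1.3 equiv), 1,4-dioxane, reflux
Reagents that add atoms: none
Why: DDQ dehydrogenation of the saturated α,β-positions gives the cross-conjugated dienone, which cannot aromatise because C4 is quaternary.

Step 3
Reactants: 6 4,4-dimethylcyclohexa-2,5-dien-1-one; 7 potassium vinyltrifluoroborate
Product: 8 (5S)-5-ethenyl-4,4-dimethylcyclohex-2-en-1-one
Conditions: [Rh(cod)2]BF4 (3 mol %), (S)-BINAP (3.3 mol %), 7 (1.3 equiv), toluene/H2O 10:1, 100 °C
Reagents that add atoms: none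
Why: Hayashi–Miyaura rhodium-catalysed asymmetric 1,4-addition desymmetrises the two homotopic enone arms, the (S)-BINAP–rhodium–vinyl species setting the future C1 centre with the same facial sense as for cyclohexenone, and the remaining, more hindered enone is left for the next step.

Step 4
Reactants: 8 (5S)-5-ethenyl-4,4-dimethylcyclohex-2-en-1-one; 9 formaldehyde
Product: 10 (5S)-5-ethenyl-2-(hydroxymethyl)-4,4-dimethylcyclohex-2-en-1-one
Conditions: 37 % aq. HCHO (3 equiv), DMAP (30 mol %), THF/H2O 1:1, 25 °C
Reagents that add atoms: none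
Why: Morita–Baylis–Hillman hydroxymethylation under DMAP catalysis places the future methylidene carbon on the enone α-carbon without touching the stereocentre or the vinyl group.

Step 5
Reactants: 10 (5S)-5-ethenyl-2-(hydroxymethyl)-4,4-dimethylcyclohex-2-en-1-one
Product: 12 (5R)-2,5-bis(hydroxymethyl)-4,4-dimethylcyclohex-2-en-1-one, via aldehyde 11 (not isolated)
Conditions: O3, CH2Cl2/MeOH, −78 °C; Me2S, −78 → 20 °C; then NaBH(OAc)3, AcOH, CH2Cl2, 0 → 20 °C
Reagents that add atoms: ozone, [O-][O+]=O
Why: Criegee ozonolysis cleaves the electron-rich vinyl group much faster than the electron-poor enone alkene, and NaBH(OAc)3 reduces only the aldehyde, so the stereocentre is untouched (the S to R change is a priority change only).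

Step 6
Reactants: 12 (5R)-2,5-bis(hydroxymethyl)-4,4-dimethylcyclohex-2-en-1-one
Product: 13 (5R)-2,5-bis(bromomethyl)-4,4-dimethylcyclohex-2-en-1-one
Conditions: CBr4 (2.5 equiv), PPh3 (2.5 equiv), CH2Cl2, 0 → 25 °C
Reagents that add atoms: carbon tetrabromide, BrC(Br)(Br)Br
Why: A double Appel reaction converts both primary alcohols by SN2 displacement, giving an allylic bromide for the chromium step and an unactivated primary bromide for the nickel step.

**Chain branch**

Step 7
Reactants: 14 but-3-yn-1-ol
Product: 15 tert-butyl(but-3-yn-1-yloxy)dimethylsilane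
Conditions: TBSCl, imidazole, CH2Cl2, 0 → 25 °C
Reagents that add atoms: tert-butyldimethylsilyl chloride, CC(C)(C)[Si](C)(C)Cl
Why: Standard silylation protects the alcohol through the organoaluminium, Grignard and copper chemistry that follows.

Step 8
Reactants: 15 tert-butyl(but-3-yn-1-yloxy)dimethylsilane; 16 ethylene oxide
Product: 19 (3E)-6-{[tert-butyl(dimethyl)silyl]oxy}-4-methylhex-3-en-1-ol, via alkenylalane 17 (not isolated), via alanate 18 (not isolated)
Conditions: Me3Al (2 equiv), Cp2ZrCl2 (20 mol %), CH2Cl2, 0 → 25 °C; evaporate; n-BuLi, hexane/THF, −78 °C; 16, −78 → 0 °C; aq. Rochelle salt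
Reagents that add atoms: trimethylaluminium, C[Al](C)C
Why: Negishi zirconium-catalysed carboalumination adds methyl and aluminium syn across the terminal alkyne with methyl on the internal carbon, and the derived alanate opens ethylene oxide with retention, which fixes the E geometry of the future C7=C8 bond.

Step 9
Reactants: 19 (3E)-6-{[tert-butyl(dimethyl)silyl]oxy}-4-methylhex-3-en-1-ol
Product: 20 {[(3E)-6-bromo-3-methylhex-3-en-1-yl]oxy}(tert-butyl)dimethylsilane
Conditions: CBr4, PPh3, 2,6-lutidine, CH2Cl2, 0 °C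
Reagents that add atoms: carbon tetrabromide, BrC(Br)(Br)Br
Why: A buffered Appel reaction gives the homoallylic bromide without touching the silyl ether or the alkene geometry.

Step 10
Reactants: 20 {[(3E)-6-bromo-3-methylhex-3-en-1-yl]oxy}(tert-butyl)dimethylsilane; 21 propyne
Product: 25 tert-butyl{[(3E,7Z)-8-iodo-3,7-dimethylocta-3,7-dien-1-yl]oxy}dimethylsilane, via Grignard reagent 22 (not isolated), via alkylcopper 23 (not isolated), via alkenylcopper 24 (not isolated)
Conditions: Mg, Et2O, reflux; CuBr·SMe2 (1 equiv), Et2O/Me2S, −45 °C; 21 (excess), −25 °C; I2, THF, −50 → 0 °C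
Reagents that add atoms: iodine, II
Why: Normant carbocupration adds the alkylcopper syn across propyne with the alkyl group on the internal carbon, and iodinolysis with retention gives the Z-alkenyl iodide that carries the geometry of the future C3=C4 bond.

Step 11
Reactants: 25 tert-butyl{[(3E,7Z)-8-iodo-3,7-dimethylocta-3,7-dien-1-yl]oxy}dimethylsilane
Product: 26 (3E,7Z)-8-iodo-3,7-dimethylocta-3,7-dien-1-ol
Conditions: TBAF, AcOH, THF, 0 → 25 °C
Reagents that add atoms: none
Why: Buffered fluoride desilylation frees the primary alcohol and leaves the alkenyl iodide intact.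

Step 12
Reactants: 26 (3E,7Z)-8-iodo-3,7-dimethylocta-3,7-dien-1-ol
Product: 27 (3E,7Z)-8-iodo-3,7-dimethylocta-3,7-dienal
Conditions: Dess–Martin periodinane, NaHCO3, CH2Cl2, 0 °C; used crude at once
Reagents that add atoms: none
Why: Dess–Martin oxidation is non-basic, so the β,γ-unsaturated aldehyde forms without migration of the alkene into conjugation.

**Union and endgame**

Step 13
Reactants: 13 (5R)-2,5-bis(bromomethyl)-4,4-dimethylcyclohex-2-en-1-one; 27 (3E,7Z)-8-iodo-3,7-dimethylocta-3,7-dienal
Product: 29 (3S,5R)-5-(bromomethyl)-3-[(1R,3E,7Z)-1-hydroxy-8-iodo-3,7-dimethylocta-3,7-dien-1-yl]-4,4-dimethyl-2-methylidenecyclohexan-1-one, via allylchromium 28 (not isolated)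
Conditions: CrCl2 (4 equiv, nickel-free), THF, 0 → 25 °C, Barbier mode
Reagents that add atoms: none
Why: In this Nozaki–Hiyama allylation divalent chromium reduces only the allylic bromide, and the 2-acylallylchromium attacks the aldehyde through its γ-carbon in a chair transition state (aldehyde chain equatorial, ring-enforced E-type allyl geometry, hence anti C10/C11) on the ring face opposite the bromomethyl group, which gives 10R,11S with the trans ring A pattern and unveils the methylidene ketone.

Step 14
Reactants: 29 (3S,5R)-5-(bromomethyl)-3-[(1R,3E,7Z)-1-hydroxy-8-iodo-3,7-dimethylocta-3,7-dien-1-yl]-4,4-dimethyl-2-methylidenecyclohexan-1-one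
Product: 30 (1R,3E,7Z)-1-[(1S,3R)-3-(bromomethyl)-2,2-dimethyl-6-methylidene-5-oxocyclohexyl]-8-iodo-3,7-dimethylocta-3,7-dien-1-yl acetate
Conditions: Ac2O, pyridine, DMAP (5 mol %), CH2Cl2, 0 °C
Reagents that add atoms: acetic anhydride, CC(=O)OC(C)=O
Why: DMAP-catalysed acylation installs the C10 acetate with retention and blocks hemiketal formation with the C13 ketone.

Step 15
Reactants: 30 (1R,3E,7Z)-1-[(1S,3R)-3-(bromomethyl)-2,2-dimethyl-6-methylidene-5-oxocyclohexyl]-8-iodo-3,7-dimethylocta-3,7-dien-1-yl acetate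
Product: 31 (1R,3Z,7E,10R,11S)-4,8,15,15-tetramethyl-12-methylidene-13-oxobicyclo[9.3.1]pentadeca-3,7-dien-10-yl acetate
Conditions: NiBr2(dme) (20 mol %), 4,4′-di-tert-butyl-2,2′-bipyridine (24 mol %), NaI (0.5 equiv), Mn powder (4 equiv), DMA, 25 °C, syringe-pump addition to 2 mM
Reagents that add atoms: none
Why: Proposed new method: an intramolecular nickel-catalysed reductive cross-electrophile coupling used as a macrocyclisation to form the C2–C3 bond and the twelve-membered ring, in which zerovalent nickel (from NiBr2(dme) and Mn) inserts into the Z-alkenyl iodide with retention, a monovalent nickel halide abstracts halogen from the primary C2 bromide (partly exchanged to iodide by NaI), the C2 radical is captured by the tethered alkenylnickel centre and reductive elimination from trivalent nickel closes the ring, while cyclisation of that radical onto the methylidene ketone is disfavoured because it needs a boat and gives an unstabilised bridgehead bicyclo[2.2.2]octyl radical; the closest known chemistry is the intermolecular nickel/bipyridine/Mn coupling of alkenyl halides with primary alkyl halides and nickel-catalysed reductive cyclisations to small rings.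

Step 16
Reactants: 31 (1R,3Z,7E,10R,11S)-4,8,15,15-tetramethyl-12-methylidene-13-oxobicyclo[9.3.1]pentadeca-3,7-dien-10-yl acetate
Product: 33 (1R,3R,4S,7R,8R,10R,11S)-3,4:7,8-diepoxy-4,8,15,15-tetramethyl-12-methylidene-13-oxobicyclo[9.3.1]pentadecan-10-yl acetate, via monoepoxide 32 (not isolated)
Conditions: D-fructose-derived Shi ketone (3 equiv), Oxone (2KHSO5·KHSO4·K2SO4, 5 equiv), NaHCO3, Bu4NHSO4 (cat.), MeCN/aq. Na2EDTA, 0 °C, pH 7–8
Reagents that add atoms: potassium peroxymonosulfate (from Oxone), [K+].[O-]S(=O)(=O)OO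
Why: In the Shi asymmetric epoxidation the chiral dioxirane attacks each trisubstituted alkene through a spiro transition state whose face is fixed at the CH carbon, which predicts R at C3 and C7 with the same ketone, and syn oxygen transfer then gives the cis 3R,4S and trans 7R,8R oxiranes while the electron-poor methylidene ketone is not oxidised.

**Compound list**
1 | isobutyraldehyde (2-methylpropanal) | CC(C)C=O | starting material
2 | methyl vinyl ketone (but-3-en-2-one) | CC(=O)C=C | starting material
3 | 2,2-dimethyl-5-oxohexanal | CC(=O)CCC(C)(C)C=O | intermediate (not isolated)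
4 | 3-hydroxy-4,4-dimethylcyclohexan-1-one (racemic) | CC1(C)CCC(=O)CC1O | intermediate (not isolated)
5 | 4,4-dimethylcyclohex-2-en-1-one | CC1(C)CCC(=O)C=C1 | intermediate
6 | 4,4-dimethylcyclohexa-2,5-dien-1-one | CC1(C)C=CC(=O)C=C1 | intermediate
7 | potassium vinyltrifluoroborate | [K+].C=C[B-](F)(F)F | starting material
8 | (5S)-5-ethenyl-4,4-dimethylcyclohex-2-en-1-one | O=C1C=CC(C)(C)[C@H](C=C)C1 | intermediate
9 | formaldehyde | C=O | starting material
10 | (5S)-5-ethenyl-2-(hydroxymethyl)-4,4-dimethylcyclohex-2-en-1-one | O=C1C(CO)=CC(C)(C)[C@H](C=C)C1 | intermediate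
11 | (1R)-4-(hydroxymethyl)-2,2-dimethyl-5-oxocyclohex-3-ene-1-carbaldehyde | O=C1C(CO)=CC(C)(C)[C@H](C=O)C1 | intermediate (not isolated)
12 | (5R)-2,5-bis(hydroxymethyl)-4,4-dimethylcyclohex-2-en-1-one | O=C1C(CO)=CC(C)(C)[C@H](CO)C1 | intermediate
13 | (5R)-2,5-bis(bromomethyl)-4,4-dimethylcyclohex-2-en-1-one | O=C1C(CBr)=CC(C)(C)[C@H](CBr)C1 | intermediate
14 | but-3-yn-1-ol | C#CCCO | starting material
15 | tert-butyl(but-3-yn-1-yloxy)dimethylsilane | C#CCCO[Si](C)(C)C(C)(C)C | intermediate
16 | ethylene oxide | C1CO1 | starting material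
17 | [(1E)-4-{[tert-butyl(dimethyl)silyl]oxy}-2-methylbut-1-en-1-yl]dimethylalumane | C[Al](C)/C=C(\C)CCO[Si](C)(C)C(C)(C)C | intermediate (not isolated)
18 | lithium butyl[(1E)-4-{[tert-butyl(dimethyl)silyl]oxy}-2-methylbut-1-en-1-yl]dimethylaluminate | [Li+].CCCC[Al-](C)(C)/C=C(\C)CCO[Si](C)(C)C(C)(C)C | intermediate (not isolated)
19 | (3E)-6-{[tert-butyl(dimethyl)silyl]oxy}-4-methylhex-3-en-1-ol | OCC/C=C(\C)CCO[Si](C)(C)C(C)(C)C | intermediate
20 | {[(3E)-6-bromo-3-methylhex-3-en-1-yl]oxy}(tert-butyl)dimethylsilane | BrCC/C=C(\C)CCO[Si](C)(C)C(C)(C)C | intermediate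
21 | propyne | CC#C | starting material
22 | [(3E)-6-{[tert-butyl(dimethyl)silyl]oxy}-4-methylhex-3-en-1-yl]magnesium bromide | Br[Mg]CC/C=C(\C)CCO[Si](C)(C)C(C)(C)C | intermediate (not isolated)
23 | [(3E)-6-{[tert-butyl(dimethyl)silyl]oxy}-4-methylhex-3-en-1-yl]copper (monovalent copper) | [Cu]CC/C=C(\C)CCO[Si](C)(C)C(C)(C)C | intermediate (not isolated)
24 | [(1Z,5E)-8-{[tert-butyl(dimethyl)silyl]oxy}-2,6-dimethylocta-1,5-dien-1-yl]copper (monovalent copper) | [Cu]/C=C(/C)CC/C=C(\C)CCO[Si](C)(C)C(C)(C)C | intermediate (not isolated)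
25 | tert-butyl{[(3E,7Z)-8-iodo-3,7-dimethylocta-3,7-dien-1-yl]oxy}dimethylsilane | I/C=C(/C)CC/C=C(\C)CCO[Si](C)(C)C(C)(C)C | intermediate
26 | (3E,7Z)-8-iodo-3,7-dimethylocta-3,7-dien-1-ol | I/C=C(/C)CC/C=C(\C)CCO | intermediate
27 | (3E,7Z)-8-iodo-3,7-dimethylocta-3,7-dienal | I/C=C(/C)CC/C=C(\C)CC=O | intermediate
28 | {[(4R)-4-(bromomethyl)-3,3-dimethyl-6-oxocyclohex-1-en-1-yl]methyl}chromium dichloride (trivalent chromium) | Cl[Cr](Cl)CC1=CC(C)(C)[C@H](CBr)CC1=O | intermediate (not isolated)
29 | (3S,5R)-5-(bromomethyl)-3-[(1R,3E,7Z)-1-hydroxy-8-iodo-3,7-dimethylocta-3,7-dien-1-yl]-4,4-dimethyl-2-methylidenecyclohexan-1-one | C=C1C(=O)C[C@@H](CBr)C(C)(C)[C@@H]1[C@H](O)C/C(C)=C/CC/C(C)=C\I | intermediate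
30 | (1R,3E,7Z)-1-[(1S,3R)-3-(bromomethyl)-2,2-dimethyl-6-methylidene-5-oxocyclohexyl]-8-iodo-3,7-dimethylocta-3,7-dien-1-yl acetate | C=C1C(=O)C[C@@H](CBr)C(C)(C)[C@@H]1[C@H](OC(C)=O)C/C(C)=C/CC/C(C)=C\I | intermediate
31 | (1R,3Z,7E,10R,11S)-4,8,15,15-tetramethyl-12-methylidene-13-oxobicyclo[9.3.1]pentadeca-3,7-dien-10-yl acetate | C=C1C(=O)C[C@H]2C/C=C(C)\CC/C=C(C)/C[C@@H](OC(C)=O)[C@H]1C2(C)C | intermediate
32 | (1R,3Z,7R,8R,10R,11S)-7,8-epoxy-4,8,15,15-tetramethyl-12-methylidene-13-oxobicyclo[9.3.1]pentadec-3-en-10-yl acetate | C=C1C(=O)C[C@H]2C/C=C(C)\CC[C@H]3O[C@]3(C)C[C@@H](OC(C)=O)[C@H]1C2(C)C | intermediate (not isolated)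
33 | (1R,3R,4S,7R,8R,10R,11S)-3,4:7,8-diepoxy-4,8,15,15-tetramethyl-12-methylidene-13-oxobicyclo[9.3.1]pentadecan-10-yl acetate | C=C1C(=O)C[C@H]2C[C@H]3O[C@@]3(C)CC[C@H]3O[C@]3(C)C[C@@H](OC(C)=O)[C@H]1C2(C)C | target

**Step count and risks**
Total step count: 16.
Longest linear sequence: 10 steps (steps 1–6 then 13–16; the chain branch, steps 7–12 then 13–16, is equally long).

Most likely to fail, step 13 (chromium allylation): the γ-carbon is hindered by the neighbouring CMe2, aldehyde 27 is prone to isomerise, and the trans/anti selectivity rests on models, not on a tested case. The fallback sets out from 13 and comes back at 29. The allylic bromide of 13 is borylated selectively (Pd(dba)2 5 mol %, B2pin2, DMSO, 50 °C; the primary bromide does not react) to give the storable allylboronate (5R)-5-(bromomethyl)-4,4-dimethyl-2-[(4,4,5,5-tetramethyl-1,3,2-dioxaborolan-2-yl)methyl]cyclohex-2-en-1-one F1. Allylboration of 27 with F1 (Sc(OTf)3 10 mol %, toluene, −78 → 0 °C) goes through the same closed chair transition state without a metal reductant and gives 29 after work-up.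

Most likely to fail, step 15 (the proposed nickel macrocyclisation): possible problems are dimerisation, β-hydride loss at C2, or interference by the methylidene ketone. The fallback uses known chemistry, sets out from 30 and comes back at 31. Finkelstein exchange (NaI, acetone, reflux) gives (1R,3E,7Z)-8-iodo-1-[(1S,3R)-3-(iodomethyl)-2,2-dimethyl-6-methylidene-5-oxocyclohexyl]-3,7-dimethylocta-3,7-dien-1-yl acetate F2. Zinc insertion into the alkyl iodide only (activated Zn dust, DMA, 40 °C) gives {[(1R,2S)-2-[(1R,3E,7Z)-1-acetoxy-8-iodo-3,7-dimethylocta-3,7-dien-1-yl]-6,6-dimethyl-3-methylidene-4-oxocyclohexyl]methyl}zinc iodide F3, which is not isolated. Slow addition of F3 to PdCl2(dppf) (10 mol %) in THF at 40 °C under high dilution closes the ring by an intramolecular Negishi coupling to give 31.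

Most likely to fail, step 16 (double Shi epoxidation): the macrocycle's own facial bias may oppose the reagent at one alkene, and the methylidene ketone is sensitive to oxidant and base.

**Further compounds**
F1 | step 13 | (5R)-5-(bromomethyl)-4,4-dimethyl-2-[(4,4,5,5-tetramethyl-1,3,2-dioxaborolan-2-yl)methyl]cyclohex-2-en-1-one | O=C1C(CB2OC(C)(C)C(C)(C)O2)=CC(C)(C)[C@H](CBr)C1
F2 | step 15 | (1R,3E,7Z)-8-iodo-1-[(1S,3R)-3-(iodomethyl)-2,2-dimethyl-6-methylidene-5-oxocyclohexyl]-3,7-dimethylocta-3,7-dien-1-yl acetate | C=C1C(=O)C[C@@H](CI)C(C)(C)[C@@H]1[C@H](OC(C)=O)C/C(C)=C/CC/C(C)=C\I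
F3 | step 15 | {[(1R,2S)-2-[(1R,3E,7Z)-1-acetoxy-8-iodo-3,7-dimethylocta-3,7-dien-1-yl]-6,6-dimethyl-3-methylidene-4-oxocyclohexyl]methyl}zinc iodide | C=C1C(=O)C[C@@H](C[Zn]I)C(C)(C)[C@@H]1[C@H](OC(C)=O)C/C(C)=C/CC/C(C)=C\I
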